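**Plan**

1. Terpene numbering used below: C1 = CH bearing CH2Ar, C4 = carbinol carbon, C5 = ring-fusion CH, C7 = CH bearing the propenyl group, C10 = quaternary ring-fusion carbon, C11 = central propenyl carbon; ring A = C1–C5 + C10, ring B = C5–C10.
2. Retrosynthetic cuts: the aryl–C(=O) bond of the isovaleryl group and the protecting groups; C11=CH2; the C7–C8 bond of ring B, which leads back to a cycloheptene C5–C6–C7=C11(CH3)–C8–C9–C10 (1,2-shift of C8 from C11 to C7); the CH2–aryl bond (B-alkyl Suzuki–Miyaura); C7=C11 (ring-closing metathesis); C10–C9 (Michael) and C5–C6 (conjugate allylation) on a cyclohexenone made from (R)-linalool.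
3. Forward order: ring A (metathesis of a linalool-derived dienol, oxidation), the chains at C5 and C10, the seven-membered ring, the arene at C1, contraction of the seven-membered ring to ring B, methylenation at C11, aryl acylation, global deprotection.
4. Feature that allows the key event: ring carbon C7 carries the exocyclic carbon C11 at ketone oxidation level (C(=CH2)CH3 from C(=O)CH3). A cyclohexane CH–C(=O)CH3 unit is what a pinacol-type shift delivers from a cycloheptane that holds C11 as a ring C(OH)CH3 next to C7–OMs.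
5. Stereochemistry: C4 from (R)-linalool; C5 by cuprate addition anti to the C4 silyloxy group; C10 by Michael addition anti to the C5 allyl group; C1 by hydroboration anti to the axial C10 methyl; C7 by base equilibration of the new acetyl group to the equatorial position.

Key step: step 15

Assumption: step 14 is drawn for OsO4 attack on the α-face (opposite the C10 methyl); the β-face cis-diol would give the same ketone 22 in step 15, so the face is not critical.

**Route**

Step 1
Reactants: 1 (R)-(−)-linalool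
Product: 2 (R)-linalool triethylsilyl ether
Conditions: Et3SiOTf, 2,6-lutidine, CH2Cl2, −78 → 0 °C
Reagents that add atoms: triethylsilyl trifluoromethanesulfonate, CC[Si](CC)(CC)OS(=O)(=O)C(F)(F)F
Why: Silyl ether formation on the tertiary alcohol with a silyl triflate; C4 is untouched and the bulky ether later shields one face of the enone.

Step 2
Reactants: 2 (R)-linalool triethylsilyl ether
Product: 4 (4R)-4-methyl-4-(triethylsilyloxy)hex-5-enal, via secondary ozonide 3 (not isolated)
Conditions: O3 (1 equiv), CH2Cl2, −78 °C; then PPh3, −78 °C → rt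
Reagents that add atoms: ozone, [O-][O+]=O
Why: Ozonolysis with reductive work-up should be chemoselective because ozone attacks the electron-rich trisubstituted alkene far faster than the hindered vinyl group.

Step 3
Reactants: 4 (4R)-4-methyl-4-(triethylsilyloxy)hex-5-enal
Product: 5 (6R)-2,6-dimethyl-6-(triethylsilyloxy)octa-1,7-dien-3-ol (both C3 epimers)
Conditions: CH2=C(CH3)MgBr, THF, −78 → 0 °C; H2O
Reagents that add atoms: isopropenylmagnesium bromide, C=C(C)[Mg]Br
Why: Grignard 1,2-addition to the aldehyde; the carbinol center is left uncontrolled because it is oxidised in step 5.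

Step 4
Reactants: 5 (6R)-2,6-dimethyl-6-(triethylsilyloxy)octa-1,7-dien-3-ol
Product: 6 (4R)-2,4-dimethyl-4-(triethylsilyloxy)cyclohex-2-en-1-ol (both C1 epimers)
Conditions: second-generation Grubbs catalyst RuCl2(=CHPh)(PCy3)(H2IMes) (5 mol%), CH2Cl2, 40 °C
Reagents that add atoms: none
Why: Ring-closing metathesis of the vinyl group and the 1,1-disubstituted alkene should close ring A with loss of ethene; no stereocenter is formed.

Step 5
Reactants: 6 (4R)-2,4-dimethyl-4-(triethylsilyloxy)cyclohex-2-en-1-ol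
Product: 7 (4R)-2,4-dimethyl-4-(triethylsilyloxy)cyclohex-2-en-1-one
Conditions: Dess–Martin periodinane, NaHCO3, CH2Cl2, 0 °C → rt
Reagents that add atoms: none
Why: Dess–Martin oxidation of the allylic alcohol gives the enone and removes the uncontrolled carbinol center.

Step 6
Reactants: 7 (4R)-2,4-dimethyl-4-(triethylsilyloxy)cyclohex-2-en-1-one
Product: 8 trimethylsilyl enol ether of the C5-allyl ketone (allyl trans to OSiEt3)
Conditions: CH2=CHCH2MgBr, CuBr·SMe2, Me3SiCl, THF, −78 °C; then Et3N, NaHCO3 (aq.)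
Reagents that add atoms: allylmagnesium bromide, C=CC[Mg]Br; chlorotrimethylsilane, C[Si](C)(C)Cl
Why: Silyl-chloride-accelerated conjugate addition of an allylcopper reagent; the allyl group should enter C5 anti to the pseudo-axial C4 silyloxy group, and trapping as the silyl enol ether fixes the enolate regiochemistry.

Step 7
Reactants: 8 trimethylsilyl enol ether
Product: 10 (2R,3R,4R)-2,4-dimethyl-2-(3-oxobutyl)-3-(prop-2-en-1-yl)-4-(triethylsilyloxy)cyclohexan-1-one, via side-chain silyl enol ether 9 (not isolated)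
Conditions: but-3-en-2-one, Tf2NH (5 mol%), CH2Cl2, −78 °C; then 1 M HCl, THF, 0 °C
Reagents that add atoms: but-3-en-2-one, C=CC(C)=O
Why: Mukaiyama–Michael addition; the C5 allyl group sits pseudo-axial (allylic 1,2-strain with the C10 methyl), so the enone should add to C10 on the opposite face and give the quaternary center with the new chain trans to allyl.

Step 8
Reactants: 10 diketone
Product: 11 triethyl{[(1R,2R,3R)-1,3-dimethyl-3-(3-methylbut-3-en-1-yl)-4-methylidene-2-(prop-2-en-1-yl)cyclohexyl]oxy}silane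
Conditions: Ph3PCH3Br, KOt-Bu, toluene, 0 °C, then 90 °C
Reagents that add atoms: methylenetriphenylphosphorane, C=P(c1ccccc1)(c1ccccc1)c1ccccc1
Why: Double Wittig methylenation; the methyl ketone should react at 0 °C (removing the 1,5-diketone before aldol or retro-Michael reactions start) and the hindered ring ketone on heating.

Step 9
Reactants: 11 triene
Product: 12 trans-fused 6-7 diene (cycloheptene C7=C11(CH3); exocyclic methylene at C1)
Conditions: second-generation Grubbs catalyst RuCl2(=CHPh)(PCy3)(H2IMes) (5 mol%), toluene (dilute), 80 °C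
Reagents that add atoms: none
Why: Ring-closing metathesis of the allyl group with the 1,1-disubstituted side-chain alkene should give the trisubstituted cycloheptene; the C1 methylene could only close a ring through a bridgehead or tetrasubstituted alkene and should stay intact.

Step 10
Reactants: 13 2,4,6-trihydroxybenzaldehyde
Product: 14 2,4,6-tris(methoxymethoxy)benzaldehyde
Conditions: NaH, CH3OCH2Cl, DMF, 0 °C → rt
Reagents that add atoms: chloromethyl methyl ether, COCCl
Why: O-Alkylation (Williamson type) of the three phenoxides.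

Step 11
Reactants: 14 2,4,6-tris(methoxymethoxy)benzaldehyde
Product: 15 3-bromo-2,4,6-tris(methoxymethoxy)benzaldehyde
Conditions: NBS, MeCN, 0 °C
Reagents that add atoms: N-bromosuccinimide, O=C1CCC(=O)N1Br
Why: Electrophilic aromatic bromination at one of the two equivalent free positions of the electron-rich ring.

Step 12
Reactants: 15 3-bromo-2,4,6-tris(methoxymethoxy)benzaldehyde
Product: 16 1-bromo-3-(dimethoxymethyl)-2,4,6-tris(methoxymethoxy)benzene
Conditions: HC(OMe)3, PPTS (cat.), MeOH, rt
Reagents that add atoms: trimethyl orthoformate, COC(OC)OC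
Why: Acid-catalysed acetalisation driven by the orthoformate; it masks the aldehyde against the ylide and organolithium reagents that follow.

Step 13
Reactants: 12 trans-fused 6-7 diene; 16 aryl bromide acetal
Product: 18 1β-(arylmethyl) 6-7 alkene, via B-alkyl-9-BBN 17 (not isolated)
Conditions: 9-BBN, THF, rt → 50 °C; then 16, Pd(OAc)2 (5 mol%), SPhos (10 mol%), K3PO4, H2O, THF, 65 °C
Reagents that add atoms: none
Why: Hydroboration followed by B-alkyl Suzuki–Miyaura coupling; 9-BBN should react only with the 1,1-disubstituted alkene and from the α-face, away from the axial C10 methyl on the neighbouring carbon, so that C1 receives H α and the CH2–aryl group ends up β (equatorial).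

Step 14
Reactants: 18 1β-(arylmethyl) 6-7 alkene
Product: 19 7α,11α-cis-diol
Conditions: OsO4 (5 mol%), NMO, acetone/H2O, rt
Reagents that add atoms: osmium tetroxide, O=[Os](=O)(=O)=O; N-methylmorpholine N-oxide, C[N+]1([O-])CCOCC1
Why: Catalytic cis-dihydroxylation of the only remaining alkene; either face gives a cis-diol that step 15 can use.

Step 15
Reactants: 19 7α,11α-cis-diol
Product: 22 7β-acetyl trans-decalin, via mesylate 20 (not isolated), via 7-epi ketone 21 (not isolated)
Conditions: MsCl, Et3N, CH2Cl2, −20 °C; then KOt-Bu, t-BuOH/THF, 0 °C → rt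
Reagents that add atoms: none
Why: MsCl should sulfonylate only the secondary C7–OH, and KOt-Bu then turns the tertiary C11–OH into an alkoxide that drives the ring bond C8–C11, antiperiplanar to C7–OMs, onto C7 as mesylate leaves, so that C11 becomes the acetyl carbonyl and the cycloheptane C5–C6–C7–C11–C8–C9–C10 becomes ring B. The closest known reaction type is the semipinacol (pinacol-type) rearrangement of 2-hydroxy sulfonates, as in the contraction of 1-methylcycloalkane-cis-1,2-diol monosulfonates to acetylcycloalkanes. Ring B is closed not by a cyclisation but by this 1,2-alkyl shift, which forms C7–C8 with inversion at C7 and expels one ring atom to the exocyclic position. The only new stereocenter, C7, is first fixed by that inversion (7-epi ketone 21 from the α-mesylate) and then equilibrated by the same base through the enolate to the equatorial 7β-acetyl group of the trans-decalin chair, so that both diol faces should end in 22. The step needs ring-carbon migration in place of methyl migration and rearrangement in place of elimination: the cis-diol geometry excludes epoxide formation, the conformer with mesylate and methyl pseudo-equatorial places the ring bond anti to the leaving group, a secondary alkyl group migrates better than methyl, and the intramolecular alkoxide-assisted shift should outrun E2.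

Step 16
Reactants: 22 7β-acetyl trans-decalin
Product: 23 7β-isopropenyl trans-decalin
Conditions: Ph3PCH3Br, KOt-Bu, THF, 0 °C → rt
Reagents that add atoms: methylenetriphenylphosphorane, C=P(c1ccccc1)(c1ccccc1)c1ccccc1
Why: Wittig methylenation of the methyl ketone; the basic ylide can only shift C7 toward the wanted equatorial isomer before the center is locked.

Step 17
Reactants: 23 7β-isopropenyl trans-decalin
Product: 25 aryl isovaleryl ketone, via aryllithium 24 (not isolated)
Conditions: n-BuLi, TMEDA, THF, 0 °C; then (CH3)2CHCH2C(=O)N(OCH3)CH3, −78 → 0 °C; H2O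
Reagents that add atoms: N-methoxy-N-methyl-3-methylbutanamide, CC(C)CC(=O)N(C)OC
Why: Directed ortho-lithiation of the one ring C–H flanked by two OMOM groups, then acylation with a Weinreb amide whose chelated adduct prevents over-addition.

Step 18
Reactants: 25 aryl isovaleryl ketone
Product: 26 target CNP0561337.1
Conditions: 2 M HCl (aq.), MeOH/THF, rt
Reagents that add atoms: water, O
Why: Acid hydrolysis should remove the three MOM ethers, the dimethyl acetal and the silyl ether in one operation without touching a stereocenter.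

**Compound list**

1 | (R)-(−)-linalool, (3R)-3,7-dimethylocta-1,6-dien-3-ol | CC(C)=CCC[C@@](C)(O)C=C | starting material
2 | triethyl{[(3R)-3,7-dimethylocta-1,6-dien-3-yl]oxy}silane | CC(C)=CCC[C@@](C)(O[Si](CC)(CC)CC)C=C | intermediate
3 | secondary ozonide (1,2,4-trioxolane) at the trisubstituted alkene of 2 | CC1(C)OOC(CC[C@@](C)(O[Si](CC)(CC)CC)C=C)O1 | intermediate
4 | (4R)-4-methyl-4-(triethylsilyloxy)hex-5-enal | O=CCC[C@@](C)(O[Si](CC)(CC)CC)C=C | intermediate
5 | (6R)-2,6-dimethyl-6-(triethylsilyloxy)octa-1,7-dien-3-ol (both C3 epimers) | C=C(C)C(O)CC[C@@](C)(O[Si](CC)(CC)CC)C=C | intermediate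
6 | (4R)-2,4-dimethyl-4-(triethylsilyloxy)cyclohex-2-en-1-ol (both C1 epimers) | CC1=C[C@](C)(O[Si](CC)(CC)CC)CCC1O | intermediate
7 | (4R)-2,4-dimethyl-4-(triethylsilyloxy)cyclohex-2-en-1-one | CC1=C[C@](C)(O[Si](CC)(CC)CC)CCC1=O | intermediate
8 | {[(3R,4R)-2,4-dimethyl-3-(prop-2-en-1-yl)-4-(triethylsilyloxy)cyclohex-1-en-1-yl]oxy}trimethylsilane (allyl trans to OSiEt3) | CC1=C(O[Si](C)(C)C)CC[C@@](C)(O[Si](CC)(CC)CC)[C@@H]1CC=C | intermediate
9 | trimethylsilyl enol ether of the side-chain ketone of 10 | CC(O[Si](C)(C)C)=CC[C@@]1(C)C(=O)CC[C@@](C)(O[Si](CC)(CC)CC)[C@@H]1CC=C | intermediate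
10 | (2R,3R,4R)-2,4-dimethyl-2-(3-oxobutyl)-3-(prop-2-en-1-yl)-4-(triethylsilyloxy)cyclohexan-1-one | CC(=O)CC[C@@]1(C)C(=O)CC[C@@](C)(O[Si](CC)(CC)CC)[C@@H]1CC=C | intermediate
11 | triethyl{[(1R,2R,3R)-1,3-dimethyl-3-(3-methylbut-3-en-1-yl)-4-methylidene-2-(prop-2-en-1-yl)cyclohexyl]oxy}silane | C=C(C)CC[C@@]1(C)C(=C)CC[C@@](C)(O[Si](CC)(CC)CC)[C@@H]1CC=C | intermediate
12 | trans-fused 6-7 diene: ring A with C1 exocyclic methylene, 4β-methyl, 4α-OSiEt3, 10β-methyl, 5α-H, fused at C5–C10 to the cycloheptene C5–C6–C7=C11(CH3)–C8–C9–C10 | C1=C(C)CC[C@@]2(C)C(=C)CC[C@@](C)(O[Si](CC)(CC)CC)[C@@H]2C1 | intermediate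
13 | 2,4,6-trihydroxybenzaldehyde | O=Cc1c(O)cc(O)cc1O | starting material
14 | 2,4,6-tris(methoxymethoxy)benzaldehyde | O=Cc1c(OCOC)cc(OCOC)cc1OCOC | intermediate
15 | 3-bromo-2,4,6-tris(methoxymethoxy)benzaldehyde | O=Cc1c(OCOC)c(Br)c(OCOC)cc1OCOC | intermediate
16 | 1-bromo-3-(dimethoxymethyl)-2,4,6-tris(methoxymethoxy)benzene | COC(OC)c1c(OCOC)c(Br)c(OCOC)cc1OCOC | intermediate
17 | B-alkyl-9-borabicyclo[3.3.1]nonane from 12 (boron on the new C1–CH2 group, C1–H α) | C1=C(C)CC[C@@]2(C)[C@H](CB3C4CCCC3CCC4)CC[C@@](C)(O[Si](CC)(CC)CC)[C@@H]2C1 | intermediate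
18 | 6-7 alkene carrying 1β-{[3-(dimethoxymethyl)-2,4,6-tris(methoxymethoxy)phenyl]methyl} (cycloheptene C7=C11 intact, 4α-OSiEt3) | C1=C(C)CC[C@@]2(C)[C@H](Cc3c(OCOC)c(C(OC)OC)c(OCOC)cc3OCOC)CC[C@@](C)(O[Si](CC)(CC)CC)[C@@H]2C1 | intermediate
19 | 7α,11α-cis-diol of 18 (C11 methyl β) | O[C@H]1[C@@](C)(O)CC[C@@]2(C)[C@H](Cc3c(OCOC)c(C(OC)OC)c(OCOC)cc3OCOC)CC[C@@](C)(O[Si](CC)(CC)CC)[C@@H]2C1 | intermediate
20 | 7-O-methanesulfonate of 19 | CS(=O)(=O)O[C@H]1[C@@](C)(O)CC[C@@]2(C)[C@H](Cc3c(OCOC)c(C(OC)OC)c(OCOC)cc3OCOC)CC[C@@](C)(O[Si](CC)(CC)CC)[C@@H]2C1 | intermediate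
21 | 7α-acetyl trans-decalin (C7 epimer of 22) | CC(=O)[C@H]1CC[C@@]2(C)[C@H](Cc3c(OCOC)c(C(OC)OC)c(OCOC)cc3OCOC)CC[C@@](C)(O[Si](CC)(CC)CC)[C@@H]2C1 | intermediate
22 | 7β-acetyl-1β-(arylmethyl)-4β,10β-dimethyl-4α-(triethylsilyloxy)-trans-decalin (5α-H) | CC(=O)[C@@H]1CC[C@@]2(C)[C@H](Cc3c(OCOC)c(C(OC)OC)c(OCOC)cc3OCOC)CC[C@@](C)(O[Si](CC)(CC)CC)[C@@H]2C1 | intermediate
23 | 7β-(prop-1-en-2-yl) analogue of 22 | C=C(C)[C@@H]1CC[C@@]2(C)[C@H](Cc3c(OCOC)c(C(OC)OC)c(OCOC)cc3OCOC)CC[C@@](C)(O[Si](CC)(CC)CC)[C@@H]2C1 | intermediate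
24 | aryllithium from 23 (lithium at the free ring position between two OMOM groups) | C=C(C)[C@@H]1CC[C@@]2(C)[C@H](Cc3c(OCOC)c(C(OC)OC)c(OCOC)c([Li])c3OCOC)CC[C@@](C)(O[Si](CC)(CC)CC)[C@@H]2C1 | intermediate
25 | 3-methylbutanoyl aryl ketone from 23 (fully protected target) | C=C(C)[C@@H]1CC[C@@]2(C)[C@H](Cc3c(OCOC)c(C(OC)OC)c(OCOC)c(C(=O)CC(C)C)c3OCOC)CC[C@@](C)(O[Si](CC)(CC)CC)[C@@H]2C1 | intermediate
26 | CNP0561337.1: 1β-[(3-formyl-2,4,6-trihydroxy-5-(3-methylbutanoyl)phenyl)methyl]-4α-hydroxy-4β,10β-dimethyl-7β-(prop-1-en-2-yl)-trans-decalin (5α-H) | C=C(C)[C@@H]1CC[C@@]2(C)[C@H](Cc3c(O)c(C=O)c(O)c(C(=O)CC(C)C)c3O)CC[C@@](C)(O)[C@@H]2C1 | target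

**Totals**

Total step count: 18. Longest linear sequence: 15 steps (steps 1–9 and 13–18); steps 10–12 make the aryl bromide.

**Steps most likely to fail**

Step 13. The hydroboration may show incomplete facial selectivity at C1, and the hindered primary alkylborane may transmetalate slowly to the di-ortho-substituted aryl palladium species, so that β-hydride elimination or protodeboronation competes. The fallback sets out from 12 and 16 and returns at 18. The same alkylborane 17 is worked up oxidatively (NaOH, H2O2) to the 1β-hydroxymethyl compound F1. Dess–Martin oxidation gives the 1β-formyl compound F2, at which stage a minor C1 epimer can be removed. The aryllithium made from 16 by bromine–lithium exchange (n-BuLi, THF, −78 °C) is added to give the benzylic alcohol F3. Conversion into the S-methyl xanthate F4 (NaH, CS2, MeI) and Barton–McCombie reduction (Bu3SnH, AIBN, toluene, 80 °C) should then give 18.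

Step 6. The organocopper reagent may add 1,2 or not at all at the β-carbon flanked by a quaternary carbon and an α-methyl group, or facial discrimination may be poor.

Step 15. Methyl migration may compete with ring-carbon migration, or base-induced elimination of the mesylate may win. The fallback sets out from 19 and returns at 22; it keeps the ring contraction but changes its mechanism. Dess–Martin oxidation of the secondary alcohol gives the seven-membered α-ketol F5. An α-ketol (acyloin) rearrangement (Al(Ot-Bu)3, toluene, 80 °C) moves C8 from C11 to the C7 carbonyl with relief of cycloheptanone strain and gives the 7-acetyl-7-hydroxy decalin F6. Acetylation (Ac2O, DMAP) gives the acetate F7, and SmI2 (THF/MeOH, −78 °C) removes the acetoxy group. A short KOt-Bu equilibration then gives 22.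

**Further compounds**

F1 | step 13 | 1β-hydroxymethyl 6-7 alkene | C1=C(C)CC[C@@]2(C)[C@H](CO)CC[C@@](C)(O[Si](CC)(CC)CC)[C@@H]2C1
F2 | step 13 | 1β-formyl 6-7 alkene | C1=C(C)CC[C@@]2(C)[C@H](C=O)CC[C@@](C)(O[Si](CC)(CC)CC)[C@@H]2C1
F3 | step 13 | benzylic alcohol from F2 and the aryllithium of 16 (carbinol epimers) | C1=C(C)CC[C@@]2(C)[C@H](C(O)c3c(OCOC)c(C(OC)OC)c(OCOC)cc3OCOC)CC[C@@](C)(O[Si](CC)(CC)CC)[C@@H]2C1
F4 | step 13 | S-methyl xanthate of F3 | C1=C(C)CC[C@@]2(C)[C@H](C(OC(=S)SC)c3c(OCOC)c(C(OC)OC)c(OCOC)cc3OCOC)CC[C@@](C)(O[Si](CC)(CC)CC)[C@@H]2C1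
F5 | step 15 | seven-membered α-ketol (C7 ketone, C11 tertiary alcohol) from 19 | O=C1[C@@](C)(O)CC[C@@]2(C)[C@H](Cc3c(OCOC)c(C(OC)OC)c(OCOC)cc3OCOC)CC[C@@](C)(O[Si](CC)(CC)CC)[C@@H]2C1
F6 | step 15 | 7-acetyl-7-hydroxy trans-decalin | CC(=O)C1(O)CC[C@@]2(C)[C@H](Cc3c(OCOC)c(C(OC)OC)c(OCOC)cc3OCOC)CC[C@@](C)(O[Si](CC)(CC)CC)[C@@H]2C1
F7 | step 15 | 7-acetoxy-7-acetyl trans-decalin | CC(=O)OC1(C(C)=O)CC[C@@]2(C)[C@H](Cc3c(OCOC)c(C(OC)OC)c(OCOC)cc3OCOC)CC[C@@](C)(O[Si](CC)(CC)CC)[C@@H]2C1
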